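(All constants were chosen freely; no experiment stands behind them.)

Target, other capture product and side product each form from the intermediate, so the share asked for was the split of one stream among its exits.

- larch: starting material 39 mM; first nucleophile 2.00 equiv; solid second nucleophile 0.800 equiv; protic impurity 19.5 mM; temperature 55 °C; time 80 min
- ash: starting material 39 mM; first nucleophile 2.00 equiv; solid second nucleophile 0.800 equiv; protic impurity 19.5 mM; temperature 25 °C; time 80 min

- the flask with the highest share of target in all that became target or other capture product or side product ("all alike" if they lie within 1.5 percentage points) (larch / ash / all alike)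
- share of target in all that became target or other capture product or side product, larch
- share of target in all that became target or other capture product or side product, ash

- solid second nucleophile is a solid; its amount is given per volume of the solution
- the constants hold at 25 °C; other temperatures follow from the activation energies and enthalpies
- at the start none of the solid second nucleophile is in solution

    solid second nucleophile ⇌ second nucleophile, rate k1*(cs1 - [second nucleophile]) while solid is left; crystals form when [second nucleophile] > cs1 (cs1 = 26 mM, k1 = 0.00714 s⁻¹)
    starting material + protic impurity → quenched substrate (k2 = 0.225 L mol⁻¹ s⁻¹, Ea2 = 52.0 kJ mol⁻¹)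
    intermediate → side product (k3 = 6.46 × 10⁻⁴ s⁻¹, Ea3 = 85.0 kJ mol⁻¹)
    first nucleophile + intermediate → target (k4 = 0.0269 L mol⁻¹ s⁻¹, Ea4 = 56.0 kJ mol⁻¹)
    starting material ⇌ intermediate (K5 = 0.0565, k5 = 1.51 × 10⁻⁴ s⁻¹, Ea5 = 92.0 kJ mol⁻¹, ΔH5 = −27.0 kJ mol⁻¹)
    second nucleophile + intermediate → other capture product (k6 = 0.0266 L mol⁻¹ s⁻¹, Ea6 = 56.0 kJ mol⁻¹)
    (constants at 25 °C)

I reckoned the split at 25 °C as two waiting times of the intermediate. Capture by the first nucleophile, held at its charge, took τT = 7.94 min. The other exits together, capture by the second nucleophile at its solubility and loss to side product, took τL = 12.5 min. The capture ratio ρ = τL/τT, a selectivity factor, came to 1.57, and the share is τL/(τT+τL), so 61.1% for ash.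

For larch, both captures, whose activation energies are equal, speed up by 7.9, but the side-product step speeds up by 23. So ρ fell to 0.815, a share of 44.9%. The share I had reckoned for ash was higher, so I chose ash.

This needed the second nucleophile to stay at 26 mM, so I wrote a balance. Its charge leaves 5.20 mM as solid once saturated. The protic impurity, at half the starting material, takes 19.5 mM of the starting material, leaving 19.5 mM for the stream. Of that stream, the second nucleophile's exit draws 3.93 mM in ash and 2.89 mM in larch, both less than the reserve.

The forecast gave ash, 43.7% for larch and 60.7% for ash, holding that “Warming to 55 °C speeds the side-product step about 23-fold but the two captures only about 8-fold”. The simulation gave ash, 44.2% for larch and 60.8% for ash.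

In ash, the quench ran first, with 93% of its turnover done by 8.00 min, when the passage to intermediate had 18% of its own behind it. In ash that passage then ran on while solid second nucleophile remained, 12.6% of its charge at 80.0 min, with 26.0 mM dissolved. Read as ρ, the shares stand at 1.55 in ash and 0.792 in larch. For a neighbour of ash charged with 98 mM of starting material I reckoned ρ = 3.94, a share of 79.8%, and that flask, its second nucleophile at 25.9 mM, gave 78.9%.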